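## Analysis of the target

Compound 27 is a trans-fused bicyclo[5.3.0]decane (a daucane-type hydroazulene) in which a cyclopentane (C1–C5) and a cycloheptane (C1, C5–C10) share the C1–C5 bond. The numbering used here is C1 (ring fusion, methyl), C2 and C3 (CH2), C4 (isopropyl carbinol), C5 (ring-fusion CH), C6 (benzoyloxy), C7 (CH2), C8 (methyl) and C9 (epoxide carbons), C10 (CH2). There are six stereocentres, C1 (R), C4 (R), C5 (S), C6 (S), C8 (R) and C9 (S): with the C1 methyl drawn up (β), the C4 hydroxyl is also β, C5–H is α, and the C6 benzoate and the epoxide oxygen are both α. Sensitive groups are the trisubstituted epoxide, which acid can open with the transannular tertiary C4 hydroxyl, the tertiary alcohol itself (ionisation, dehydration) and the benzoate. The difficulty lies at C5, which sits between an all-carbon quaternary centre (C1) and a tertiary carbinol (C4): the C1 methyl must be placed cis to the C4 hydroxyl and the C5 hydrogen trans to both. The strategy rests on the 1,3-relationship of the C4 hydroxyl and the C1 methyl across C5, together with the oxygen on C6 next to C5: a CH2 group can be handed from the C4 oxygen to a C1=C5 alkene as a cyclopropane, and the C5–CH2 bond can be released again once C6 is a carbonyl group.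

## Retrosynthetic reasoning

27 ⇒ 25 + 26. The ester C–O bond is cut last. The secondary C6 hydroxyl of 25 is the only acylable one, and the ester is kept away from the reductive and organometallic steps.

25 ⇒ 24. The two epoxide C–O bonds are removed. In 24 the C6 hydroxyl is homoallylic to C8=C9 and lies on the α face, so a metal-catalysed hydroperoxide epoxidation can be delivered to that face. The angular methyl on C1 screens the other face, so both effects point the same way.

24 ⇒ 23. The C6–H bond is removed. The C4 hydroxyl of ketol 23 is β and 1,3 to the carbonyl, so a hydride bound to that oxygen reaches C6 from the β face and leaves the C6 oxygen α. An external hydride would come from the α face, away from the angular methyl, and give the wrong epimer.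

23 ⇒ 21. The C1 methyl and the C5 hydrogen are traced back to a CH2 bridge between C1 and C5. Reductive cleavage of the cyclopropyl ketone 21 breaks the C5–CH2 bond, the one that overlaps with the C6 carbonyl, and leaves CH3 on C1 and an enolate at C5. C1 is thereby made with certainty, but C5 is left to a protonation.

21 ⇒ 20. Only the oxidation level at C6 changes. The secondary carbinol of 20 is oxidised beside the tertiary one.

20 ⇒ 18 + 19 (key step). The C1–CH2 and C5–CH2 bonds are cut to the flat dienediol 18. Cutting here lets the C4 oxygen deliver the carbon to its own face of a tetrasubstituted alkene, which intermolecular methylation of a C1 electrophile could not guarantee. The C6 oxygen is carried as a free hydroxyl: it is cis to the C4 hydroxyl, so as a silyl ether it would screen the face that must be attacked, and as an alkoxide it helps.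

18 ⇒ 17 ⇒ 15 + 16. After desilylation, the C4–isopropyl bond is cut to enone 15. The C6 silyloxy group is the only stereocentre of 15 and steers the nucleophile to the opposite face of the C4 carbonyl, which puts the C4 hydroxyl cis to the C6 oxygen. C6 therefore serves as a relay and is erased later at the ketone stage.

15 ⇒ 14 ⇒ 13. The C8=C9 alkene is cut by ring-closing metathesis to the allyl and 2-methylallyl chains of 13. The cis C1=C5 alkene holds them together. The C4 carbonyl is carried as a dioxolane.

13 ⇒ 12 ⇒ 9 + 10. The C6–C7 bond is cut to aldehyde 9 and the 2-methylallyl nucleophile 10. A reagent-controlled allylboration sets C6 directly. The sequence of chromium-mediated coupling to an iodo-enone, oxidation and oxazaborolidine reduction was considered for C6; it was set aside because the reduction would have to choose between two enone-type carbonyl groups and would pass through a ketone prone to alkene migration.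

9 ⇒ 6 + 7; 6 ⇒ 5 ⇒ 2 + 3; 2 ⇒ 1. C5–C6 is cut to the alkenyllithium from bromo ketal 6 and the formyl donor 7. The allyl group comes from 3 by addition to the brominated vinylogous ester 2 and carbonyl transposition. Bromination is done on 1, before any isolated alkene is present.

## Alternatives that were turned down

Alternative 1: The bonds C1–C5, C10–C9 and C9–C8 are cut at once, back to the acyclic (Z)-alkenyl bromide A2. In the forward step, zerovalent palladium (from Pd(OAc)2 and a bisphosphine) under CO inserts into C5–Br, a 5-exo carbopalladation of the C1=C10 alkene forms C1–C5, CO is taken up at the neopentyl C10–Pd bond, and the acylpalladium closes the seven-membered ring on the allyl terminus before β-hydride elimination, giving dienone A1.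
- For: three C–C bonds and both rings form in one operation, and the quaternary C1 is created in the ring-closing event. On bonds formed per step it is stronger than the chosen route.
- Against: C1 is set only by 1,3-induction from the C4 silyloxy centre in a flexible chain. The seven-membered acylpalladation must outrun direct Heck closure onto the allyl group and premature CO insertion.
- Against: A1 carries oxygen at C9 instead of C6 and an exocyclic methylene at C8. The C9 carbonyl has to be removed and transposed into C8=C9, and H and O have to be added across C5=C6 on the hindered α face.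
- Against: A2 needs an enantiopure acyclic tertiary carbinol.
- Comparison: the chosen route is longer to the bicycle, but every oxygen sits where the target has it, and C1 is set by intramolecular delivery from C4.

Alternative 2: C7–C8 is cut, with a ring expansion in the forward sense. The diazoketone A4 with Cu(acac)2 cyclopropanates its tethered silyl enol ether (C7–C8 and a transient C7–C9 bond), and fluoride then cleaves C7–C9 to give the cycloheptane-1,4-dione A3.
- For: the cyclopropanation–fragmentation is dependable and brings the C6 carbonyl into place. C1, C4 and C5 are already fixed in the cyclopentane before the large ring is made; on the ring-fusion question this is stronger than the chosen route, which leaves C5 to an enolate protonation.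
- Against: the hard part is moved into A4, a cyclopentane with two fully substituted centres and an epimerisable, β-silyloxy acyl centre at C5.
- Against: A3 carries a second ketone at C9 and a saturated C8. The two carbonyl groups must be told apart, C9 must be turned into C8=C9 toward C8 and not C10, and the C8 centre made in the key step is erased.
- Comparison: the chosen route has C8=C9 from the metathesis and a single carbonyl at C6, so fewer corrective steps follow its key step.

Alternative 3: C1–C5 is cut as a 1,2-shift. The decalin epoxy alcohol A6 rearranges with Et2AlCl or TiCl4: C5–O opens, C1 migrates from C6 to C5, ring B contracts and ring A expands, giving ketol A5, which is the same compound as 23.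
- For: the shift is stereospecific, with retention at C1 and inversion at C5, so the trans ring fusion follows from the epoxide geometry. On this point it is stronger than the chosen route. It also joins the same endgame.
- Against: A6 needs a decalin with the quaternary C1 methyl, the ring-fusion carbinol C6 and a face-selective epoxidation of an isopropyl-bearing alkene, all in one relative configuration.
- Against: the Lewis acid can open the epoxide at the tertiary C4 instead. The bond that must migrate is an endocyclic bond of ring B, whose anti-periplanar alignment with C5–O needs a strained conformation, so migration of C7 to a bridged ketone competes.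
- Comparison: in place of stereospecificity at C5, the chosen route offers a stereocentre-free alkene as key substrate, reached in ten steps from an achiral cyclopentenone with one reagent-controlled centre, and full control of the C1/C4 relationship.

Key step: step 11

Assumption: (+)-B-methoxydiisopinocampheylborane is the antipode made from (−)-α-pinene, and its 2-methylallyl derivative is taken to attack the Re face of an aldehyde, as the allyl analogue does when it converts benzaldehyde into (R)-1-phenylbut-3-en-1-ol.

## Route

Step 1
Reactants: 1 3-ethoxycyclopent-2-en-1-one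
Product: 2 2-bromo-3-ethoxycyclopent-2-en-1-one
Conditions: N-bromosuccinimide, CH2Cl2, 0 °C to rt
Reagents that add atoms: N-bromosuccinimide, O=C1CCC(=O)N1Br
Why: Electrophilic bromination of the vinylogous ester at its nucleophilic α-carbon (future C5), done before any isolated alkene is present; no stereocentre is formed.

Step 2
Reactants: 2 2-bromo-3-ethoxycyclopent-2-en-1-one; 3 allylmagnesium bromide
Product: 5 2-bromo-3-(prop-2-en-1-yl)cyclopent-2-en-1-one, via tertiary allylic alcohol 4 (not isolated)
Conditions: allylMgBr, THF, −78 to 0 °C; then 1 M HCl, 0 °C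
Reagents that add atoms: allylmagnesium bromide 3, C=CC[Mg]Br; water, O
Why: Stork–Danheiser transposition: 1,2-addition to the vinylogous ester carbonyl (future C1), then acid ionises alcohol 4, water adds at the ethoxy carbon and ethanol is lost, which moves the carbonyl to the future C4. Cold, brief acid keeps the allyl group out of conjugation.

Step 3
Reactants: 5 2-bromo-3-(prop-2-en-1-yl)cyclopent-2-en-1-one
Product: 6 6-bromo-7-(prop-2-en-1-yl)-1,4-dioxaspiro[4.4]non-6-ene
Conditions: Me3SiOCH2CH2OSiMe3, Me3SiOTf (cat.), CH2Cl2, −78 to −20 °C
Reagents that add atoms: 1,2-bis(trimethylsilyloxy)ethane, C[Si](C)(C)OCCO[Si](C)(C)C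
Why: Noyori ketalisation under aprotic conditions at low temperature, which ketalises enones without moving the ring double bond or drawing the allyl group into conjugation; the ketone is masked for the lithiation and the aldehyde chemistry at C6.

Step 4
Reactants: 6 6-bromo-7-(prop-2-en-1-yl)-1,4-dioxaspiro[4.4]non-6-ene; 7 N,N-dimethylformamide
Product: 9 7-(prop-2-en-1-yl)-1,4-dioxaspiro[4.4]non-6-ene-6-carbaldehyde, via alkenyllithium 8 (not isolated)
Conditions: t-BuLi (2 equiv), THF, −78 °C; then 7; then H2O
Reagents that add atoms: N,N-dimethylformamide 7, CN(C)C=O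
Why: Lithium–bromine exchange (the second equivalent of t-BuLi destroys t-BuBr) gives the masked α-anion of the enone; formylation with 7 and hydrolysis of the hemiaminal install C6 as an aldehyde. No stereocentre is formed.

Step 5
Reactants: 9 7-(prop-2-en-1-yl)-1,4-dioxaspiro[4.4]non-6-ene-6-carbaldehyde; 10 (2-methylprop-2-en-1-yl)magnesium chloride
Product: 12 (1R)-3-methyl-1-[7-(prop-2-en-1-yl)-1,4-dioxaspiro[4.4]non-6-en-6-yl]but-3-en-1-ol, via borinate ester 11 (not isolated)
Conditions: (+)-B-methoxydiisopinocampheylborane, 10, Et2O, −78 °C to rt; then 9, −78 °C; then NaOH, H2O2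
Reagents that add atoms: (2-methylprop-2-en-1-yl)magnesium chloride 10, CC(=C)C[Mg]Cl
Why: Brown asymmetric allylboration: the 2-methylallylborane made in the flask adds to the aldehyde through a closed chair (Zimmerman–Traxler) transition state. The isopinocampheyl groups from (−)-α-pinene direct attack to the Re face of the formyl group, which forms C6–C7 and sets C6 as R; oxidative work-up cleaves borinate 11.

Step 6
Reactants: 12 (1R)-3-methyl-1-[7-(prop-2-en-1-yl)-1,4-dioxaspiro[4.4]non-6-en-6-yl]but-3-en-1-ol
Product: 13 tert-butyldimethylsilyl ether of 12
Conditions: t-BuMe2SiCl, imidazole, DMF, rt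
Reagents that add atoms: tert-butyldimethylsilyl chloride, CC(C)(C)[Si](C)(C)Cl
Why: Silylation of the secondary alcohol under basic conditions that leave the ketal intact; the bulky, non-chelating silyl ether is the steering group for step 9.

Step 7
Reactants: 13 tert-butyldimethylsilyl ether of 12
Product: 14 ethylene ketal of (8R)-8-[(tert-butyldimethylsilyl)oxy]-6-methyl-3,4,7,8-tetrahydroazulen-1(2H)-one
Conditions: second-generation Grubbs catalyst RuCl2(=CHPh)(H2IMes)(PCy3) (5 mol%), CH2Cl2 (0.005 M), 40 °C
Reagents that add atoms: none
Why: Ring-closing olefin metathesis: initiation at the monosubstituted allyl terminus and closure on the 1,1-disubstituted alkene. The cis tetrasubstituted C1=C5 alkene holds both chains on one side, so the seven-membered ring with the trisubstituted C8=C9 alkene should close readily, with loss of ethene.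

Step 8
Reactants: 14 ethylene ketal of (8R)-8-[(tert-butyldimethylsilyl)oxy]-6-methyl-3,4,7,8-tetrahydroazulen-1(2H)-one
Product: 15 (8R)-8-[(tert-butyldimethylsilyl)oxy]-6-methyl-3,4,7,8-tetrahydroazulen-1(2H)-one
Conditions: pyridinium p-toluenesulfonate (cat.), acetone–H2O, rt
Reagents that add atoms: water, O
Why: Acid-catalysed hydrolysis of the dioxolane through the allyl-stabilised oxocarbenium ion; the acid is too weak to cleave the secondary silyl ether or to move the skipped C8=C9 alkene into conjugation.

Step 9
Reactants: 15 (8R)-8-[(tert-butyldimethylsilyl)oxy]-6-methyl-3,4,7,8-tetrahydroazulen-1(2H)-one; 16 isopropyllithium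
Product: 17 (1R,8R)-8-[(tert-butyldimethylsilyl)oxy]-6-methyl-1-(propan-2-yl)-1,2,3,4,7,8-hexahydroazulen-1-ol
Conditions: i-PrLi, CeCl3, THF, −78 °C; then H2O
Reagents that add atoms: isopropyllithium 16, [Li]C(C)C
Why: Organocerium 1,2-addition to the enone carbonyl; the low basicity avoids enolisation at C3 and at the doubly allylic C10, and the fully substituted C1 disfavours 1,4-addition. The C6 silyloxy group stands pseudoaxial on the β face to escape the C4 carbonyl oxygen and screens that face, so isopropyl should enter from the α face: the C4 hydroxyl is β, cis to the C6 oxygen, and C4 is R (1,3-induction from C6).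

Step 10
Reactants: 17 (1R,8R)-8-[(tert-butyldimethylsilyl)oxy]-6-methyl-1-(propan-2-yl)-1,2,3,4,7,8-hexahydroazulen-1-ol
Product: 18 (1R,8R)-6-methyl-1-(propan-2-yl)-1,2,3,4,7,8-hexahydroazulene-1,8-diol
Conditions: Bu4NF, THF, 0 °C to rt
Reagents that add atoms: none
Why: Fluoride cleavage of the silyl ether; the free C6 hydroxyl, cis to the C4 hydroxyl, then acts as a second directing group instead of a screen on the face where the methylene must arrive.

Step 11
Reactants: 18 (1R,8R)-6-methyl-1-(propan-2-yl)-1,2,3,4,7,8-hexahydroazulene-1,8-diol; 19 diiodomethane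
Product: 20 (1R,2R,7R,10R)-4-methyl-10-(propan-2-yl)tricyclo[5.3.1.0(1,7)]undec-4-ene-2,10-diol
Conditions: Et2Zn, CH2I2, CH2Cl2, −15 to 0 °C; then aq. NH4Cl
Reagents that add atoms: diiodomethane 19, ICI
Why: Hydroxyl-directed Simmons–Smith cyclopropanation in the Furukawa variant; the closest known reaction type is the alkoxide-directed cyclopropanation of cyclic allylic alcohols with fully substituted ring-fusion alkenes. Et2Zn converts both hydroxyl groups into zinc alkoxides and forms the carbenoid EtZnCH2I with CH2I2, which binds to the alkoxide oxygen atoms. Methylene is then transferred in one concerted syn step through a butterfly-type transition state to C1 and C5, so the C1–CH2 and C5–CH2 bonds form together and the three-membered ring closes by a [2+1] addition across the alkene. Both C1 and C5 become stereocentres (R and R in 20) and both are fixed by the C4 alkoxide, supported by the C6 alkoxide on the same β face, so the future methyl ends cis to the C4 hydroxyl. The step needs face selectivity, which the two cis allylic alkoxides secure, and chemoselectivity over C8=C9, which rests on the much faster directed transfer to the allylic alkene. Because the C6 oxygen is homoallylic to C8=C9, the carbenoid is kept near stoichiometric and the temperature low.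

Step 12
Reactants: 20 (1R,2R,7R,10R)-4-methyl-10-(propan-2-yl)tricyclo[5.3.1.0(1,7)]undec-4-ene-2,10-diol
Product: 21 (1S,7R,10R)-10-hydroxy-4-methyl-10-(propan-2-yl)tricyclo[5.3.1.0(1,7)]undec-4-en-2-one
Conditions: Dess–Martin periodinane, NaHCO3, CH2Cl2, 0 °C to rt
Reagents that add atoms: none
Why: Dess–Martin oxidation touches only the secondary alcohol, and the bicarbonate buffer keeps the tertiary cyclopropyl carbinol from ionising. The C6 stereocentre, having relayed its information to C4, is removed and the carbonyl is placed next to the cyclopropane.

Step 13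
Reactants: 21 (1S,7R,10R)-10-hydroxy-4-methyl-10-(propan-2-yl)tricyclo[5.3.1.0(1,7)]undec-4-en-2-one
Product: 23 (3R,3aR,8aR)-3-hydroxy-6,8a-dimethyl-3-(propan-2-yl)-2,3,3a,5,8,8a-hexahydroazulen-4(1H)-one, via dilithium enolate 22 (not isolated)
Conditions: Li, NH3–THF, −78 °C; then solid NH4Cl
Reagents that add atoms: none
Why: Dissolving-metal cleavage of a cyclopropyl ketone: the C6 ketyl overlaps with the exocyclic C5–CH2 bond and not with the ring-fusion bond C1–C5 near the carbonyl plane, so C5–CH2 breaks, the primary carbanion is protonated to the C1 methyl, and the C5=C6 enolate 22 is protected from further reduction. Protonation of 22 at C5 on the α face gives the trans ring fusion (C5 R), the ketol with C6 and the isopropyl group on opposite faces of the cyclopentane; this protonation is not secured by the substrate and is treated below as the least secure stereocentre.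

Step 14
Reactants: 23 (3R,3aR,8aR)-3-hydroxy-6,8a-dimethyl-3-(propan-2-yl)-2,3,3a,5,8,8a-hexahydroazulen-4(1H)-one
Product: 24 (3R,3aS,4S,8aR)-6,8a-dimethyl-3-(propan-2-yl)-1,2,3,3a,4,5,8,8a-octahydroazulene-3,4-diol
Conditions: Me4NBH(OAc)3, MeCN–AcOH, −30 to 0 °C
Reagents that add atoms: none
Why: Evans–Saksena reduction: acetate is exchanged for the C4 hydroxyl at boron, and hydride is delivered within a six-membered chair-like transition state to the β face of C6. The C6 hydroxyl therefore ends α (C6 S), anti to the C4 oxygen and equatorial; an external hydride would come from the α face, away from the angular methyl, and give the epimer.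

Step 15
Reactants: 24 (3R,3aS,4S,8aR)-6,8a-dimethyl-3-(propan-2-yl)-1,2,3,3a,4,5,8,8a-octahydroazulene-3,4-diol
Product: 25 (3R,3aS,4S,6R,7S,8aR)-6,7-epoxy-6,8a-dimethyl-3-(propan-2-yl)decahydroazulene-3,4-diol
Conditions: VO(acac)2 (cat.), t-BuOOH, CH2Cl2, 0 °C to rt
Reagents that add atoms: tert-butyl hydroperoxide, CC(C)(C)OO
Why: Vanadium-catalysed epoxidation directed by the homoallylic C6 hydroxyl: its vanadate ester delivers the peroxide oxygen to the α face of C8=C9, the face also left open by the angular methyl. This sets C8 (R) and C9 (S).

Step 16
Reactants: 25 (3R,3aS,4S,6R,7S,8aR)-6,7-epoxy-6,8a-dimethyl-3-(propan-2-yl)decahydroazulene-3,4-diol; 26 benzoyl chloride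
Product: 27 (3R,3aS,4S,6R,7S,8aR)-6,7-epoxy-3-hydroxy-6,8a-dimethyl-3-(propan-2-yl)decahydroazulen-4-yl benzoate
Conditions: BzCl, pyridine, 4-(dimethylamino)pyridine (cat.), CH2Cl2, 0 °C to rt
Reagents that add atoms: benzoyl chloride 26, O=C(Cl)c1ccccc1
Why: Nucleophile-catalysed acylation of the secondary C6 hydroxyl; the tertiary C4 hydroxyl is too hindered to react, and the basic medium leaves the epoxide closed.

## Compound list

1 | 3-ethoxycyclopent-2-en-1-one | CCOC1=CC(=O)CC1 | starting material
2 | 2-bromo-3-ethoxycyclopent-2-en-1-one | CCOC1=C(Br)C(=O)CC1 | intermediate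
3 | allylmagnesium bromide | C=CC[Mg]Br | starting material
4 | rac-2-bromo-3-ethoxy-1-(prop-2-en-1-yl)cyclopent-2-en-1-ol (tertiary allylic alcohol, not isolated) | C=CCC1(O)CCC(OCC)=C1Br | intermediate
5 | 2-bromo-3-(prop-2-en-1-yl)cyclopent-2-en-1-one | C=CCC1=C(Br)C(=O)CC1 | intermediate
6 | 6-bromo-7-(prop-2-en-1-yl)-1,4-dioxaspiro[4.4]non-6-ene | C=CCC1=C(Br)C2(CC1)OCCO2 | intermediate
7 | N,N-dimethylformamide | CN(C)C=O | starting material
8 | [7-(prop-2-en-1-yl)-1,4-dioxaspiro[4.4]non-6-en-6-yl]lithium (not isolated) | [Li]C1=C(CC=C)CCC12OCCO2 | intermediate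
9 | 7-(prop-2-en-1-yl)-1,4-dioxaspiro[4.4]non-6-ene-6-carbaldehyde | O=CC1=C(CC=C)CCC12OCCO2 | intermediate
10 | (2-methylprop-2-en-1-yl)magnesium chloride | CC(=C)C[Mg]Cl | starting material
11 | B,B-diisopinocampheylborinate of 12 (not isolated) | CC(=C)C[C@@H](OB([C@H]1C[C@H]2C[C@@H]([C@@H]1C)C2(C)C)[C@H]1C[C@H]2C[C@@H]([C@@H]1C)C2(C)C)C1=C(CC=C)CCC12OCCO2 | intermediate
12 | (1R)-3-methyl-1-[7-(prop-2-en-1-yl)-1,4-dioxaspiro[4.4]non-6-en-6-yl]but-3-en-1-ol | CC(=C)C[C@@H](O)C1=C(CC=C)CCC12OCCO2 | intermediate
13 | tert-butyldimethylsilyl ether of 12 (C6 R) | CC(=C)C[C@@H](O[Si](C)(C)C(C)(C)C)C1=C(CC=C)CCC12OCCO2 | intermediate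
14 | ethylene ketal of (8R)-8-[(tert-butyldimethylsilyl)oxy]-6-methyl-3,4,7,8-tetrahydroazulen-1(2H)-one | C1COC2(O1)CCC1=C2[C@H](O[Si](C)(C)C(C)(C)C)CC(C)=CC1 | intermediate
15 | (8R)-8-[(tert-butyldimethylsilyl)oxy]-6-methyl-3,4,7,8-tetrahydroazulen-1(2H)-one | O=C1CCC2=C1[C@H](O[Si](C)(C)C(C)(C)C)CC(C)=CC2 | intermediate
16 | isopropyllithium | [Li]C(C)C | starting material
17 | (1R,8R)-8-[(tert-butyldimethylsilyl)oxy]-6-methyl-1-(propan-2-yl)-1,2,3,4,7,8-hexahydroazulen-1-ol | CC(C)[C@]1(O)CCC2=C1[C@H](O[Si](C)(C)C(C)(C)C)CC(C)=CC2 | intermediate
18 | (1R,8R)-6-methyl-1-(propan-2-yl)-1,2,3,4,7,8-hexahydroazulene-1,8-diol (both hydroxyls β) | CC(C)[C@]1(O)CCC2=C1[C@H](O)CC(C)=CC2 | intermediate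
19 | diiodomethane | ICI | starting material
20 | (1R,2R,7R,10R)-4-methyl-10-(propan-2-yl)tricyclo[5.3.1.0(1,7)]undec-4-ene-2,10-diol (cyclopropane CH2 on the face of both hydroxyls) | CC(C)[C@]1(O)CC[C@@]23C[C@]21[C@H](O)CC(C)=CC3 | intermediate
21 | (1S,7R,10R)-10-hydroxy-4-methyl-10-(propan-2-yl)tricyclo[5.3.1.0(1,7)]undec-4-en-2-one | CC(C)[C@]1(O)CC[C@@]23C[C@]21C(=O)CC(C)=CC3 | intermediate
22 | dilithium C4-alkoxide C5=C6 enolate (C1 R, C4 R; not isolated) | CC(C)[C@]1(O[Li])CC[C@]2(C)CC=C(C)CC(O[Li])=C21 | intermediate
23 | (3R,3aR,8aR)-3-hydroxy-6,8a-dimethyl-3-(propan-2-yl)-2,3,3a,5,8,8a-hexahydroazulen-4(1H)-one | CC(C)[C@]1(O)CC[C@]2(C)CC=C(C)CC(=O)[C@H]21 | intermediate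
24 | (3R,3aS,4S,8aR)-6,8a-dimethyl-3-(propan-2-yl)-1,2,3,3a,4,5,8,8a-octahydroazulene-3,4-diol | CC(C)[C@]1(O)CC[C@]2(C)CC=C(C)C[C@H](O)[C@H]21 | intermediate
25 | (3R,3aS,4S,6R,7S,8aR)-6,7-epoxy-6,8a-dimethyl-3-(propan-2-yl)decahydroazulene-3,4-diol | CC(C)[C@]1(O)CC[C@]2(C)C[C@@H]3O[C@]3(C)C[C@H](O)[C@H]21 | intermediate
26 | benzoyl chloride | O=C(Cl)c1ccccc1 | starting material
27 | (3R,3aS,4S,6R,7S,8aR)-6,7-epoxy-3-hydroxy-6,8a-dimethyl-3-(propan-2-yl)decahydroazulen-4-yl benzoate | CC(C)[C@]1(O)CC[C@]2(C)C[C@@H]3O[C@]3(C)C[C@H](OC(=O)c3ccccc3)[C@H]21 | target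

## Step count and uncertain steps

Total step count: 16. Longest linear sequence: 16 steps (1 to 27).

Step 11 (key step). Methylene transfer to the tetrasubstituted, doubly flanked C1=C5 alkene may be slow, so that cyclopropanation of the C8=C9 alkene, which is homoallylic to the C6 oxygen, competes. The zinc iodide formed may also ionise the tertiary allylic alcohol or the cyclopropyl carbinols of the product. The fallback replaces cyclopropanation and ring opening by a conjugate methylation. It sets out from 18: MnO2 in CH2Cl2 oxidises only the secondary allylic C6 hydroxyl to the cross-conjugated hydroxy dienone (1R)-1-hydroxy-6-methyl-1-(propan-2-yl)-2,3,4,7-tetrahydroazulen-8(1H)-one F1. Me2CuLi with Me3SiCl in THF at −78 °C then adds methyl to C1 on the face away from the isopropyl group, that is cis to the C4 oxygen, and enolate and alkoxide are silylated to the bis(trimethylsilyl) enol ether F2. Citric acid in methanol cleaves both silyl groups and the route is rejoined at 23. The ring fusion is then again decided by protonation at C5.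

Step 13. Protonation of the C5 enolate may take place on the β face. The α face carries the isopropyl group of C4 and the ring carbon C10, the C4 lithium alkoxide can chelate the enolate oxygen and turn the isopropyl group over the α face, and the C4 hydroxyl can relay a proton on its own face. Kinetic protonation would then lead to the cis ring fusion, although the trans ketol is the less strained isomer. Correction by base is ruled out: deprotonation at C7 with migration of C8=C9 into conjugation, and retro-aldol cleavage or dehydration of the β-hydroxy ketone, are faster than epimerisation at the hindered C5. The fallback sets C5–H by radical hydrogen abstraction inside a temporary siloxane instead of by enolate protonation. It sets out from 17: (bromomethyl)chlorodimethylsilane and imidazole in DMF give the (bromomethyl)dimethylsilyl ether F3. Bu3SnH and azobisisobutyronitrile in benzene at 80 °C generate the α-silyl radical, which closes in the 6-endo mode on C1, the alkene terminus flanked by two CH2 groups, whereas C5 lies between C4 and C6. The C5 radical, now the one-atom bridge of a bicyclo[3.2.1] siloxane, takes hydrogen from the stannane on the face away from the O–Si–CH2 bridge and gives the trans-fused cyclic siloxane F4. Bu4NF in DMF at 70 °C cleaves the Si–C bond with protonation (C1 methyl), frees the C4 hydroxyl and removes the C6 silyl ether, giving (3R,3aS,4R,8aR)-6,8a-dimethyl-3-(propan-2-yl)-1,2,3,3a,4,5,8,8a-octahydroazulene-3,4-diol F5, the C6 epimer of 24. Dess–Martin periodinane oxidises its secondary hydroxyl and the route is rejoined at 23.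

Step 9. The hindered secondary organocerium reagent may enolise the ketone or reduce it by β-hydride transfer, and the facial control by the C6 silyloxy group may be incomplete if that group does not stay pseudoaxial. The fallback uses a smaller sp2 nucleophile and a later selective hydrogenation. It sets out from 15: isopropenylmagnesium bromide with CeCl3 in THF at −78 °C adds in the same facial sense to give the isopropenyl carbinol F6. H2 with RhCl(PPh3)3 in benzene then reduces only the 1,1-disubstituted alkene beside the trisubstituted and tetrasubstituted ones, and the route is rejoined at 17.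

Step 14. Exchange of the hindered tertiary C4 hydroxyl at boron may be slow, so that undirected hydride delivery from the α face gives the C6 epimer, and the acidic medium may move the β,γ-alkene. The fallback uses thermodynamic control instead of directed delivery. It sets out from 23: Li in NH3–THF with methanol at −78 °C reduces the ketone through the ketyl to the more stable equatorial 6α-alcohol, which avoids the 1,3-diaxial clash with the angular methyl, and the route is rejoined at 24. No new compound is passed (entry F0).

Step 15. The vanadium centre may act as a Lewis acid and let the C4 hydroxyl open the new epoxide across the ring, or the oxidant may attack the secondary alcohol. The fallback reverses the order and relies on steric instead of directed control. It sets out from 24: benzoyl chloride, pyridine and 4-(dimethylamino)pyridine give (3R,3aS,4S,8aR)-3-hydroxy-6,8a-dimethyl-3-(propan-2-yl)-1,2,3,3a,4,5,8,8a-octahydroazulen-4-yl benzoate F7. 3-Chloroperbenzoic acid with NaHCO3 in CH2Cl2 at 0 °C then epoxidises C8=C9 from the α face, which the angular methyl leaves open, and the route is rejoined at 27.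

## Further compounds

F1 | step 11 | (1R)-1-hydroxy-6-methyl-1-(propan-2-yl)-2,3,4,7-tetrahydroazulen-8(1H)-one | CC(C)[C@]1(O)CCC2=C1C(=O)CC(C)=CC2
F2 | step 11 | bis(trimethylsilyl) derivative of 23 (C4 silyl ether, C5=C6 silyl enol ether; C1 R, C4 R) | CC(C)[C@]1(O[Si](C)(C)C)CC[C@]2(C)CC=C(C)CC(O[Si](C)(C)C)=C21
F3 | step 13 | (bromomethyl)dimethylsilyl ether of 17 at the C4 oxygen | CC(C)[C@]1(O[Si](C)(C)CBr)CCC2=C1[C@H](O[Si](C)(C)C(C)(C)C)CC(C)=CC2
F4 | step 13 | trans-fused cyclic siloxane bridging the C4 oxygen and the C1 methylene, C6 tert-butyldimethylsilyl ether | CC(C)[C@]12O[Si](C)(C)C[C@@]3(CC1)CC=C(C)C[C@@H](O[Si](C)(C)C(C)(C)C)[C@@H]23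
F5 | step 13 | (3R,3aS,4R,8aR)-6,8a-dimethyl-3-(propan-2-yl)-1,2,3,3a,4,5,8,8a-octahydroazulene-3,4-diol | CC(C)[C@]1(O)CC[C@]2(C)CC=C(C)C[C@@H](O)[C@H]21
F6 | step 9 | isopropenyl analogue of 17 (C4 hydroxyl cis to the C6 silyloxy group) | CC(=C)[C@]1(O)CCC2=C1[C@H](O[Si](C)(C)C(C)(C)C)CC(C)=CC2
F0 | step 14 | none | none
F7 | step 15 | (3R,3aS,4S,8aR)-3-hydroxy-6,8a-dimethyl-3-(propan-2-yl)-1,2,3,3a,4,5,8,8a-octahydroazulen-4-yl benzoate | CC(C)[C@]1(O)CC[C@]2(C)CC=C(C)C[C@H](OC(=O)c3ccccc3)[C@H]21
A1 | alternative 1 | C4 triethylsilyl ether of 4-isopropyl-1-methyl-8-methylidenebicyclo[5.3.0]dec-5-en-9-one (route numbering) | CC(C)[C@]1(O[Si](CC)(CC)CC)CC[C@]2(C)CC(=O)C(=C)CC=C21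
A2 | alternative 1 | (4Z,6R)-5-bromo-9-methyl-6-(propan-2-yl)-6-[(triethylsilyl)oxy]deca-1,4,9-triene | CC(C)[C@](O[Si](CC)(CC)CC)(CCC(C)=C)/C(Br)=C/CC=C
A3 | alternative 2 | C4 tert-butyldimethylsilyl ether of the trans-fused 1,8-dimethyl-4-isopropylbicyclo[5.3.0]decane-6,9-dione (route numbering) | CC(C)[C@]1(O[Si](C)(C)C(C)(C)C)CC[C@]2(C)CC(=O)[C@@H](C)CC(=O)[C@H]21
A4 | alternative 2 | cyclopentyl diazomethyl ketone with the C4 silyl ether, the C1 methyl and a (Z)-2-(trimethylsilyloxy)but-2-enyl chain on C1 | CC(C)[C@]1(O[Si](C)(C)C(C)(C)C)CC[C@](C)(C/C(O[Si](C)(C)C)=C/C)[C@H]1C(=O)C=[N+]=[N-]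
A5 | alternative 3 | (3R,3aR,8aR)-3-hydroxy-6,8a-dimethyl-3-(propan-2-yl)-2,3,3a,5,8,8a-hexahydroazulen-4(1H)-one | CC(C)[C@]1(O)CC[C@]2(C)CC=C(C)CC(=O)[C@H]21
A6 | alternative 3 | decalin syn-4,5-epoxy-6-ol with C1 methyl, C4 isopropyl and C8=C9 alkene (route numbering) | CC(C)[C@]12CC[C@]3(C)CC=C(C)C[C@]3(O)[C@H]1O2
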